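**Retrosynthetic overview**
1. Enabling feature: in target 28 the ketone carbon C1 and the lactam carbonyl carbon C9a face each other across the nine-membered ring D. Rejoined as C1=C9a, they are the β- and α-carbons of a pyrrole (ring E: N4, C3, C2, C1, C9a) fused to a cyclohexane (ring F: C9a, C9, C10, C11, C12, C1). Ring D is therefore an oxidatively cleaved tetrahydroindole.
2. In that pyrrole, C5–N4–C9a is a 1,3-ambiphile (N–CH2+ at C5, nucleophilic α-carbon C9a), and the chain C6–C9 of azepane ring C is written as a diene. One cationic (4+3) annulation makes C5–C6 and C9a–C9, closes rings C and F, and sets C9 (step 9).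
3. After the key step: alkene saturation, ester-to-acid change, and ozonolysis of C1=C9a (rings E and F vanish, ring D appears). The C3 carboxyl group, which blocked and tempered the pyrrole, is then spent as the trigger of a decarboxylative vinylogous Mannich reaction (C3, C18). Hydrogenation completes ring B (C20).
4. Before the key step: precursor 14 is built from commercial pieces by Suzuki–Miyaura coupling (C1–C12), organocatalytic Mukaiyama–Michael addition (C10, C11), cis-hydrogenation (C12), vinyl addition/1,4-elimination (diene) and enolate methylation (C13).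
5. Ring order: E and unsaturated A (bought) → A saturated (step 5) → C and F (step 9) → D at the expense of E and F (step 12) → B (steps 15 and 16).

Key step: step 9

Numbering used throughout: N4. C3, C2, C1 are the N-bearing CH, the CH2 and the ketone carbon. C12, C11, C10, C9 are the next four atoms of ring D (C10 bears ethyl). C9a is the lactam carbonyl carbon. C5–C8 are the four CH2 groups from N4 to C9. C13 (CHMe) and C14 (C=O) complete lactone ring A on C12/C11. C18 (OCH), C19, C20 (CHMe) and C21 (C=O) form lactone ring B on C3. Ring C is N4, C5–C9, C9a.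
Remark on the chemistry: the carbinol centre C8 of 10 and 11 and the centre C3 of 23 and 26 are carried as epimer mixtures because both are erased later. The ozonide 21 is drawn without configuration at C1 and C9a.

Step 1
Reactants: 1 methyl 4-bromo-1H-pyrrole-2-carboxylate
Product: 2 methyl 4-bromo-1-(methoxymethyl)-1H-pyrrole-2-carboxylate
Conditions: MOMCl, K2CO3, DMF, 0 °C to rt
Reagents that add atoms: chloromethyl methyl ether (MOMCl), COCCl
Why: N-alkylation of the acidic acylpyrrole N–H (SN2 on an α-chloro ether) installs the N–CH2–OMe group whose CH2 is the future C5; no stereocentre is formed.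

Step 2
Reactants: 2 methyl 4-bromo-1-(methoxymethyl)-1H-pyrrole-2-carboxylate; 3 4-bromofuran-2(5H)-one
Product: 5 methyl 1-(methoxymethyl)-4-(5-oxo-2,5-dihydrofuran-3-yl)-1H-pyrrole-2-carboxylate, via pinacol boronate 4 (not isolated)
Conditions: B2pin2, PdCl2(dppf) (3 mol %), KOAc, 1,4-dioxane, 90 °C; then 3, aq K3PO4, 70 °C
Reagents that add atoms: bis(pinacolato)diboron, CC1(C)OB(OC1(C)C)B1OC(C)(C)C(C)(C)O1 (its boryl group is carried by 4 only)
Why: Miyaura borylation followed in the same pot by Suzuki–Miyaura coupling with the β-bromobutenolide forms the C1–C12 bond on achiral material, so the acidic butenolide CH2 is of no concern.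

Step 3
Reactants: 5 methyl 1-(methoxymethyl)-4-(5-oxo-2,5-dihydrofuran-3-yl)-1H-pyrrole-2-carboxylate
Product: 6 methyl 1-(methoxymethyl)-4-{5-[(triisopropylsilyl)oxy]furan-3-yl}-1H-pyrrole-2-carboxylate
Conditions: TIPSOTf, Et3N, CH2Cl2, 0 °C
Reagents that add atoms: triisopropylsilyl triflate, CC(C)[Si](OS(=O)(=O)C(F)(F)F)(C(C)C)C(C)C
Why: Soft enolisation and O-silylation of a butenolide gives the aromatic 2-silyloxyfuran, the vinylogous nucleophile for C11.

Step 4
Reactants: 6 methyl 1-(methoxymethyl)-4-{5-[(triisopropylsilyl)oxy]furan-3-yl}-1H-pyrrole-2-carboxylate; 7 (E)-pent-2-enal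
Product: 8 methyl 1-(methoxymethyl)-4-{(2S)-5-oxo-2-[(3R)-1-oxopentan-3-yl]-2,5-dihydrofuran-3-yl}-1H-pyrrole-2-carboxylate (10R,11S)
Conditions: (2S,5S)-5-benzyl-2-tert-butyl-3-methylimidazolidin-4-one (20 mol %), 2,4-dinitrobenzoic acid (20 mol %), H2O (2 equiv), CH2Cl2, −40 °C
Reagents that add atoms: none
Why: Iminium-catalysed vinylogous Mukaiyama–Michael addition, in which the benzyl arm of the catalyst blocks one face of the E-iminium ion of 7 so that the furan carbon C11 bonds to the open face of C10 (10R), while the open transition state, tunable through acid co-catalyst and solvent, should set 11S; the ester-deactivated pyrrole does not compete as nucleophile.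

Step 5
Reactants: 8 butenolide aldehyde (10R,11S)
Product: 9 methyl 1-(methoxymethyl)-4-{(2S,3R)-5-oxo-2-[(3R)-1-oxopentan-3-yl]oxolan-3-yl}-1H-pyrrole-2-carboxylate (cis-lactone; 10R,11S,12R)
Conditions: H2 (3 atm), 10% Pd/C, EtOAc, rt
Reagents that add atoms: none
Why: Heterogeneous syn-hydrogenation of the β-aryl butenolide from the face opposite to the branched C11 substituent should place C12–H cis to C11–H, giving the cis-4,5-disubstituted lactone that a conjugate addition could not give.

Step 6
Reactants: 9 cis-lactone aldehyde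
Product: 11 methyl 4-{(2S,3R)-2-[(3R)-5-(methoxycarbonyloxy)hept-6-en-3-yl]-5-oxooxolan-3-yl}-1-(methoxymethyl)-1H-pyrrole-2-carboxylate (both C8 epimers), via bromomagnesium alkoxide 10 (not isolated)
Conditions: CH2=CHMgBr (1.1 equiv), THF, −78 °C; then ClCO2Me, −78 to 0 °C
Reagents that add atoms: vinylmagnesium bromide, C=C[Mg]Br; methyl chloroformate, COC(=O)Cl
Why: Chemoselective Grignard 1,2-addition to the aldehyde (far faster than to lactone or pyrrole ester at −78 °C) brings in C7 and C6, and the alkoxide is acylated in the flask; the C8 centre needs no control.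

Step 7
Reactants: 11 allylic methyl carbonate
Product: 12 methyl 4-{(2S,3R)-2-[(3R,4E)-hepta-4,6-dien-3-yl]-5-oxooxolan-3-yl}-1-(methoxymethyl)-1H-pyrrole-2-carboxylate
Conditions: Pd(PPh3)4 (5 mol %), 1,4-dioxane, 90 °C
Reagents that add atoms: none
Why: Decarboxylative 1,4-elimination of an allylic carbonate catalysed by zerovalent palladium (ionisation to the π-allyl complex, then β-hydride loss from C9, the only available site) should give the E-configured C9=C8–C7=C6 diene and erase C8.

Step 8
Reactants: 12 diene lactone
Product: 14 methyl 4-{(2S,3R,4S)-2-[(3R,4E)-hepta-4,6-dien-3-yl]-4-methyl-5-oxooxolan-3-yl}-1-(methoxymethyl)-1H-pyrrole-2-carboxylate, via lithium enolate 13 (not isolated)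
Conditions: LDA (1.05 equiv), THF, −78 °C; then MeI, −78 to −40 °C
Reagents that add atoms: iodomethane, CI; lithium diisopropylamide, CC(C)[N-]C(C)C.[Li+] (lithium is carried by 13 only)
Why: Kinetic lactone enolate alkylation in which MeI approaches the face opposite to the two cis substituents at C11 and C12, setting 13S (methyl trans to the pyrrolyl group), which is also the more stable epimer.

Step 9
Reactants: 14 methyl 4-{(2S,3R,4S)-2-[(3R,4E)-hepta-4,6-dien-3-yl]-4-methyl-5-oxooxolan-3-yl}-1-(methoxymethyl)-1H-pyrrole-2-carboxylate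
Product: 17 tetracyclic pyrrole ester (rings A, C, E, F; CO2Me at C3; Z-C7=C8; 9R,10R,11S,12R,13S), via N-methylenepyrrolium ion 15 (not isolated), via allyl cation 16 (not isolated)
Conditions: HNTf2 (10 mol %), (CF3)2CHOH/CH2Cl2 1:4, slow addition of 14 to 0.002 M, 0 °C to rt
Reagents that add atoms: none
Why: Proposed new method: acid ionises the N,O-acetal of 14 (the same event by which N-alkoxymethyl groups are removed from acylpyrroles) to the N-methylenepyrrolium ion 15; its CH2 carbon C5 is attacked by the unsubstituted diene terminus C6 to give allyl cation 16 (C7–C9), which is captured at C9 by the pyrrole α-carbon C9a, and loss of the C9a proton restores the pyrrole, so C5–N4–C9a acts as a 1,3-ambiphile in a stepwise cationic (4+3) annulation. The closest known reaction types are the Lewis-acid-induced (3+2) annulation of N-(heteroatom-methyl)azoles with alkenes, the aza-Prins/Friedel–Crafts cascade and the intramolecular (4+3) cycloaddition of allyl cations with tethered dienes. The C9a–C9 bond closes carbocycle F in the 6-exo-trig mode and, together with C5–C6, azepine ring C in the 7-endo-trig mode, the s-cis diene delivering the Z-C7=C8 bond. The one new stereocentre, C9, is controlled by the chair-like transition state of ring F, in which the C10 ethyl group, the C11 oxygen and the C8 arm are all equatorial and only C13 of the cis-fused lactone is axial; this puts C8 trans to ethyl (9R), and since the allylic Friedel–Crafts bond can re-ionise in acid, this most stable epimer should also be the product of equilibration. The step needs (4+3) rather than (3+2) regiochemistry and intramolecular rather than intermolecular capture. Closure at C7 would lock an E-alkene into an eight-membered ring, whereas the three-atom tether C10–C12 holds C9 over C9a; the C3 ester blocks the other α-position and tempers the pyrrole against self-alkylation, and high dilution in a cation-stabilising, poorly nucleophilic medium suppresses oligomerisation.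

Step 10
Reactants: 17 tetracyclic pyrrole ester (Z-C7=C8)
Product: 18 saturated tetracyclic pyrrole ester (ring C fully saturated; 9R,10R,11S,12R,13S)
Conditions: H2 (1 atm), 10% Pd/C, EtOAc, rt
Reagents that add atoms: none
Why: Chemoselective heterogeneous hydrogenation of the isolated Z-alkene, to which the acyl-stabilised pyrrole is inert, removes the only other ozone-sensitive bond.

Step 11
Reactants: 18 saturated tetracyclic pyrrole ester
Product: 20 tetracyclic pyrrole-C3-carboxylic acid, via lithium carboxylate 19 (not isolated)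
Conditions: LiI (10 equiv), pyridine, 115 °C; then 1 M HCl, 0 °C
Reagents that add atoms: lithium iodide, [Li+].[I-] (lithium is carried by 19 only)
Why: SN2 dealkylation at the ester methyl carbon does not depend on the low carbonyl reactivity of a pyrrole ester, spares the lactone (secondary, hindered C11–O), and is done here so that no basic step is needed once the β-acyloxy, β-amido ketone exists.

Step 12
Reactants: 20 tetracyclic pyrrole-C3-carboxylic acid
Product: 22 (Z)-2,3-didehydro keto-lactam acid (rings A, C, D; CO2H at C3; 9R,10R,11S,12S,13S), via secondary ozonide 21 (not isolated)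
Conditions: O3, CH2Cl2, −78 °C, stopped at first excess; then Me2S, −78 °C to rt
Reagents that add atoms: ozone, [O-][O+]=O
Why: Witkop-type oxidative cleavage by ozonolysis, in which electrophilic ozone should add to the tetrasubstituted, alkyl- and nitrogen-flanked C1=C9a bond rather than to the carboxyl-conjugated C2=C3 bond, while the product, an enamide bearing two acceptors, resists further ozone; C9a becomes the lactam carbonyl, C1 the ketone, and rings E and F merge into ring D.

Step 13
Reactants: 22 (Z)-2,3-didehydro keto-lactam acid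
Product: 23 keto-lactam C3-carboxylic acid (C3 epimers)
Conditions: H2 (1 atm), 10% Pd/C, EtOAc, rt
Reagents that add atoms: none
Why: Hydrogenation of an electron-poor dehydroamino acid is fast and leaves ketone, lactam and lactone untouched; the C3 centre formed is erased in step 15, so no selectivity is needed.

Step 14
Reactants: 24 3-methylfuran-2(5H)-one
Product: 25 3-methyl-2-[(triisopropylsilyl)oxy]furan
Conditions: TIPSOTf, Et3N, CH2Cl2, 0 °C
Reagents that add atoms: triisopropylsilyl triflate, CC(C)[Si](OS(=O)(=O)C(F)(F)F)(C(C)C)C(C)C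
Why: Soft enolisation and O-silylation of the butenolide gives the silyloxyfuran that carries all five carbons of ring B.

Step 15
Reactants: 23 keto-lactam C3-carboxylic acid; 25 3-methyl-2-[(triisopropylsilyl)oxy]furan
Product: 27 19,20-didehydro derivative of the target (butenolide at C3; 3S,9R,10R,11S,12S,13S,18S), via C3 acetate 26 (not isolated)
Conditions: PhI(OAc)2 (1.5 equiv), I2 (0.5 equiv), CH2Cl2, visible light, rt; then 25, BF3·OEt2, −78 °C
Reagents that add atoms: (diacetoxyiodo)benzene, CC(=O)OI(OC(C)=O)c1ccccc1 (its acetate is carried by 26 only)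
Why: One-pot radical decarboxylation–oxidation of an N-acyl amino acid to the N,O-acetal, followed by a vinylogous Mannich reaction of the derived N-acyliminium ion; the silyloxyfuran should attack C3 from the face of ring D opposite to the C5–C8 bridge and lactone ring A (3S) and in the threo sense usual for cyclic N-acyliminium ions (18S).

Step 16
Reactants: 27 19,20-didehydro derivative of the target
Product: 28 target CNP0311700.2 (3S,9R,10R,11S,12S,13S,18S,20S)
Conditions: H2 (1 atm), 10% Pd/C, EtOAc, rt
Reagents that add atoms: none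
Why: Heterogeneous hydrogenation of the α-methylbutenolide from the face opposite to the bulky C18 substituent should give the cis-2,4-disubstituted lactone (20S) under neutral conditions that do not touch the base-sensitive ketone.

**Compound list**
1 | methyl 4-bromo-1H-pyrrole-2-carboxylate | COC(=O)c1cc(Br)c[nH]1 | starting material
2 | methyl 4-bromo-1-(methoxymethyl)-1H-pyrrole-2-carboxylate | COCn1cc(Br)cc1C(=O)OC | intermediate
3 | 4-bromofuran-2(5H)-one | O=C1C=C(Br)CO1 | starting material
4 | methyl 1-(methoxymethyl)-4-(4,4,5,5-tetramethyl-1,3,2-dioxaborolan-2-yl)-1H-pyrrole-2-carboxylate | COCn1cc(B2OC(C)(C)C(C)(C)O2)cc1C(=O)OC | intermediate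
5 | methyl 1-(methoxymethyl)-4-(5-oxo-2,5-dihydrofuran-3-yl)-1H-pyrrole-2-carboxylate | COCn1cc(C2=CC(=O)OC2)cc1C(=O)OC | intermediate
6 | methyl 1-(methoxymethyl)-4-{5-[(triisopropylsilyl)oxy]furan-3-yl}-1H-pyrrole-2-carboxylate | COCn1cc(-c2coc(O[Si](C(C)C)(C(C)C)C(C)C)c2)cc1C(=O)OC | intermediate
7 | (E)-pent-2-enal | CC/C=C/C=O | starting material
8 | methyl 1-(methoxymethyl)-4-{(2S)-5-oxo-2-[(3R)-1-oxopentan-3-yl]-2,5-dihydrofuran-3-yl}-1H-pyrrole-2-carboxylate | CC[C@H](CC=O)[C@@H]1OC(=O)C=C1c1cn(COC)c(C(=O)OC)c1 | intermediate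
9 | methyl 1-(methoxymethyl)-4-{(2S,3R)-5-oxo-2-[(3R)-1-oxopentan-3-yl]oxolan-3-yl}-1H-pyrrole-2-carboxylate | CC[C@H](CC=O)[C@@H]1OC(=O)C[C@@H]1c1cn(COC)c(C(=O)OC)c1 | intermediate
10 | bromomagnesium alkoxide of the C8 allylic alcohol (C8 epimers) | CC[C@H](CC(C=C)O[Mg]Br)[C@@H]1OC(=O)C[C@@H]1c1cn(COC)c(C(=O)OC)c1 | intermediate
11 | methyl 4-{(2S,3R)-2-[(3R)-5-(methoxycarbonyloxy)hept-6-en-3-yl]-5-oxooxolan-3-yl}-1-(methoxymethyl)-1H-pyrrole-2-carboxylate (C8 epimers) | CC[C@H](CC(C=C)OC(=O)OC)[C@@H]1OC(=O)C[C@@H]1c1cn(COC)c(C(=O)OC)c1 | intermediate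
12 | methyl 4-{(2S,3R)-2-[(3R,4E)-hepta-4,6-dien-3-yl]-5-oxooxolan-3-yl}-1-(methoxymethyl)-1H-pyrrole-2-carboxylate | CC[C@H](/C=C/C=C)[C@@H]1OC(=O)C[C@@H]1c1cn(COC)c(C(=O)OC)c1 | intermediate
13 | lithium enolate of lactone 12 | CC[C@H](/C=C/C=C)[C@@H]1OC([O-])=C[C@@H]1c1cn(COC)c(C(=O)OC)c1.[Li+] | intermediate
14 | methyl 4-{(2S,3R,4S)-2-[(3R,4E)-hepta-4,6-dien-3-yl]-4-methyl-5-oxooxolan-3-yl}-1-(methoxymethyl)-1H-pyrrole-2-carboxylate | CC[C@H](/C=C/C=C)[C@@H]1OC(=O)[C@@H](C)[C@@H]1c1cn(COC)c(C(=O)OC)c1 | intermediate
15 | N-methylenepyrrolium ion from 14 (cation) | CC[C@H](/C=C/C=C)[C@@H]1OC(=O)[C@@H](C)[C@@H]1C1=C[N+](=C)C(C(=O)OC)=C1 | intermediate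
16 | allyl cation C7–C9 after C5–C6 bond formation (cation) | CC[C@H]1[C@@H]2OC(=O)[C@@H](C)[C@@H]2c2cn(CC/C=C\[CH+]1)c(C(=O)OC)c2 | intermediate
17 | tetracyclic pyrrole ester: pyrrole E (CO2Me at C3) fused at C1–C9a to ring F and bridged N4–C5H2–C6H2–C7H=C8H–C9 (Z), ethyl at C10, lactone A cis-fused at C11–C12, methyl at C13; 9R,10R,11S,12R,13S | CC[C@H]1[C@@H]2OC(=O)[C@@H](C)[C@@H]2c2cc(C(=O)OC)n3c2[C@@H]1/C=C\CC3 | intermediate
18 | 7,8-dihydro derivative of 17 (ring C saturated) | CC[C@H]1[C@@H]2OC(=O)[C@@H](C)[C@@H]2c2cc(C(=O)OC)n3c2[C@@H]1CCCC3 | intermediate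
19 | lithium carboxylate of 20 | CC[C@H]1[C@@H]2OC(=O)[C@@H](C)[C@@H]2c2cc(C(=O)[O-])n3c2[C@@H]1CCCC3.[Li+] | intermediate
20 | tetracyclic pyrrole-C3-carboxylic acid (18 with CO2H in place of CO2Me) | CC[C@H]1[C@@H]2OC(=O)[C@@H](C)[C@@H]2c2cc(C(=O)O)n3c2[C@@H]1CCCC3 | intermediate
21 | secondary ozonide bridging C1 and C9a of 20 | CC[C@H]1[C@@H]2OC(=O)[C@@H](C)[C@@H]2C23C=C(C(=O)O)N4CCCC[C@H]1C4(OO2)O3 | intermediate
22 | (Z)-2,3-didehydro keto-lactam acid: ring D with C1=O, C2H=C3(CO2H)–N4, C9a=O, bridged by ring C, lactone A at C11–C12; 9R,10R,11S,12S,13S | CC[C@H]1[C@@H]2OC(=O)[C@@H](C)[C@@H]2C(=O)/C=C(/C(=O)O)N2CCCC[C@H]1C2=O | intermediate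
23 | keto-lactam C3-carboxylic acid (2,3-dihydro-22, C3 epimers) | CC[C@H]1[C@@H]2OC(=O)[C@@H](C)[C@@H]2C(=O)CC(C(=O)O)N2CCCC[C@H]1C2=O | intermediate
24 | 3-methylfuran-2(5H)-one | CC1=CCOC1=O | starting material
25 | 3-methyl-2-[(triisopropylsilyl)oxy]furan | Cc1ccoc1O[Si](C(C)C)(C(C)C)C(C)C | intermediate
26 | C3 acetate (N,O-acetal; 23 with OAc in place of CO2H, C3 epimers) | CC[C@H]1[C@@H]2OC(=O)[C@@H](C)[C@@H]2C(=O)CC(OC(C)=O)N2CCCC[C@H]1C2=O | intermediate
27 | 19,20-didehydro derivative of the target (4-methyl-5-oxo-2,5-dihydrofuran-2-yl group at C3; 3S,9R,10R,11S,12S,13S,18S) | CC[C@H]1[C@@H]2OC(=O)[C@@H](C)[C@@H]2C(=O)C[C@@H]([C@@H]2C=C(C)C(=O)O2)N2CCCC[C@H]1C2=O | intermediate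
28 | CNP0311700.2 (3S,9R,10R,11S,12S,13S,18S,20S) | CC[C@H]1[C@@H]2OC(=O)[C@@H](C)[C@@H]2C(=O)C[C@@H]([C@@H]2C[C@H](C)C(=O)O2)N2CCCC[C@H]1C2=O | target

**Step count**
Total step count: 16. Longest linear sequence: 15 (steps 1–13, 15, 16).

**Steps most likely to fail**

Step 9.
- What may go wrong: the N-methylenepyrrolium ion may be intercepted by methanol or by a second pyrrole faster than by the diene. The allyl cation may lose the C10 proton to give a triene. Closure at C9 may also show poor facial selectivity.
- Fallback (known chemistry, the ring bonds made one at a time): it sets out from 14. HCl in MeOH removes the methoxymethyl group to give the N–H pyrrole diene F1. Catalytic TfOH in CH2Cl2 protonates the diene terminus, and intramolecular Friedel–Crafts hydroarylation closes ring F to the C9-(E)-propenyl tricycle F2. N-Alkylation with 4-bromobut-1-ene and Cs2CO3 in DMF gives the N-butenyl tricycle F3. Ring-closing metathesis with the second-generation Grubbs catalyst in CH2Cl2 at 40 °C closes ring C at C7=C8 and comes back to the route at 17.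

Step 12.
- What may go wrong: ozone may add across the two α-carbons or attack C3 at the carboxyl-bearing position with loss of CO2. The first-formed product may also be over-oxidised.
- Fallback: it replaces the one-stage dipolar cleavage by oxygen transfer followed by glycol cleavage, and sets out from 20. Dimethyldioxirane in moist acetone at −40 °C epoxidises the more electron-rich C1=C9a bond, and water opens the epoxide at the nitrogen-stabilised carbon to give the C1,C9a-dihydroxy pyrroline acid F4. This compound can be purified and checked before NaIO4 in THF/H2O cleaves the diol. The fallback comes back to the route at 22.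

Step 4.
- What may go wrong: the aryl group next to the nucleophilic furan carbon may slow the addition until hydrolysis of the silyloxyfuran takes over, and it may erode the simple diastereoselectivity.
- Fallback: it changes the order of bond construction and sets out from 3. Silylation (TIPSOTf, Et3N) gives 4-bromo-2-[(triisopropylsilyl)oxy]furan F5, which carries only a bromine atom beside the reacting carbon. The same iminium-catalysed addition to 7 should give the bromobutenolide aldehyde F6. Suzuki–Miyaura coupling of F6 with boronate 4 (isolated for this purpose after the first stage of step 2) follows under nearly neutral fluoride conditions (Pd2(dba)3, [HP(t-Bu)3]BF4, KF, THF, rt), chosen to spare the acidic C11–H. The fallback comes back to the route at 8.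

**Further compounds**
F1 | step 9 | methyl 4-{(2S,3R,4S)-2-[(3R,4E)-hepta-4,6-dien-3-yl]-4-methyl-5-oxooxolan-3-yl}-1H-pyrrole-2-carboxylate | CC[C@H](/C=C/C=C)[C@@H]1OC(=O)[C@@H](C)[C@@H]1c1c[nH]c(C(=O)OC)c1
F2 | step 9 | N–H tricycle (rings A, E, F) with (E)-prop-1-enyl at C9 and CO2Me at C3; 9R,10R,11S,12R,13S | CC[C@H]1[C@@H]2OC(=O)[C@@H](C)[C@@H]2c2cc(C(=O)OC)[nH]c2[C@@H]1/C=C/C
F3 | step 9 | N-(but-3-en-1-yl) derivative of F2 | CC[C@H]1[C@@H]2OC(=O)[C@@H](C)[C@@H]2c2cc(C(=O)OC)n(CCC=C)c2[C@@H]1/C=C/C
F4 | step 12 | C1,C9a-dihydroxy-1,9a-dihydro derivative of acid 20 | CC[C@H]1[C@@H]2OC(=O)[C@@H](C)[C@@H]2C2(O)C=C(C(=O)O)N3CCCC[C@H]1C23O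
F5 | step 4 | 4-bromo-2-[(triisopropylsilyl)oxy]furan | Brc1coc(O[Si](C(C)C)(C(C)C)C(C)C)c1
F6 | step 4 | (3R)-3-[(2S)-3-bromo-5-oxo-2,5-dihydrofuran-2-yl]pentanal | CC[C@H](CC=O)[C@@H]1OC(=O)C=C1Br
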